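**Plan**

Numbering: ring C1 (olefinic, methyl-bearing), C2 (olefinic CH), C3, C4, C5 (CHMe), C6 (quaternary); chain C7–C15 runs from C6 to sulfur.
Retrosynthesis: cut the guanidine C–N bond and the C15–S bond (sulfinate alkylation), then C8–C9 (B-alkyl Suzuki coupling with an (E)-vinyl iodide made from geranyl acetate), then remove a C3 oxygen and cut C4–C5 and C1–C6 of the ring.
Enabling feature: C5 and C6 carry cis methyls and C6 a one-carbon branch (C7); this is (E)-2-methylbut-2-enal with its olefin as C5–C6 and its formyl carbon as C7, so the ring is its [4+2] adduct with a 2-silyloxypenta-1,3-diene that supplies C1–C4.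
Forward: the only ring is closed first by this cycloaddition; C7 becomes a vinyl group, the enol ether is converted into the C1=C2 olefin (dehydrogenation, then allylic deoxygenation), the chain is joined at C8–C9, and sulfone and guanidine come last.
Stereochemistry: C5/C6 relative configuration from the E enal (suprafacial addition), absolute configuration from the chiral oxazaborolidinium catalyst; C13=C14 from geranyl acetate, C9=C10 from syn hydrozirconation of a 2-alkyne.

Key step: step 2

Assumption: the (S)-configured oxazaborolidinium cation is taken to guide the diene to the Cα-re/Cβ-si face of the α-methyl enal, as in its additions to 2-methylacrolein; should the sense of induction prove opposite, the (R)-catalyst is used with no other change.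

**Route**

Step 1
Reactants: 1 (E)-pent-3-en-2-one
Product: 2 (E)-triisopropyl(penta-1,3-dien-2-yloxy)silane
Conditions: TIPSOTf, Et3N, Et2O, 0 °C → rt
Reagents that add atoms: triisopropylsilyl trifluoromethanesulfonate, CC(C)[Si](C(C)C)(C(C)C)OS(=O)(=O)C(F)(F)F
Why: Soft enolisation with silyl triflate and amine removes a proton from the α'-methyl group under kinetic control, and O-silylation should give the cross-conjugated 2-silyloxy diene with the E olefin untouched (silyl enol ether formation).

Step 2
Reactants: 2 (E)-triisopropyl(penta-1,3-dien-2-yloxy)silane; 3 (E)-2-methylbut-2-enal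
Product: 4 (1S,6R)-1,2,6-trimethyl-4-[(triisopropylsilyl)oxy]cyclohex-3-ene-1-carbaldehyde (mixture of C2 epimers)
Conditions: (S)-1-(2-methylphenyl)-3,3-diphenyltetrahydro-1H,3H-pyrrolo[1,2-c][1,3,2]oxazaborole (20 mol %), HNTf2 (18 mol %), CH2Cl2, −78 → −40 °C
Reagents that add atoms: none
Why: The boron cation formed from the oxazaborolidine and HNTf2 binds the formyl oxygen of 3 and lowers its LUMO, and the ring then closes in one concerted but asynchronous [4+2] event in which the C4–C5 bond (diene CH2 terminus to the enal β-carbon) runs ahead of the C1–C6 bond; the closest known reaction type is the oxazaborolidinium-catalysed enantioselective Diels–Alder addition of α-substituted enals to 2-silyloxy-1,3-dienes. The six-membered ring is closed by intermolecular suprafacial–suprafacial cycloaddition, both ring bonds being made in this one step. At C5 and C6 the relative configuration follows from retention of the E geometry of 3 (the two methyls end cis, the formyl carbon trans to the C5 methyl), and the absolute configuration from the catalyst, whose aryl group screens one face of the bound s-trans enal so that the diene adds to the Cα-re/Cβ-si face. The third centre (C1 of the target, C2 of 4) depends on endo or exo approach and is left uncontrolled, because step 4 makes this carbon trigonal. The step needs regioselectivity, secured by the silyloxy group and the terminal methyl of 2, which both place the largest HOMO coefficient on the CH2 terminus, and enantioselectivity, secured by the formyl C–H···O contact that fixes the enal on the catalyst; the bulky triisopropylsilyl group suppresses silyl transfer and Mukaiyama-type 1,2-addition.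

Step 3
Reactants: 4 (1S,6R)-1,2,6-trimethyl-4-[(triisopropylsilyl)oxy]cyclohex-3-ene-1-carbaldehyde
Product: 5 {[(4S,5R)-4-ethenyl-3,4,5-trimethylcyclohex-1-en-1-yl]oxy}tri(propan-2-yl)silane (mixture of C3 epimers)
Conditions: Ph3PCH3Br, KN(SiMe3)2, THF, 0 °C → rt
Reagents that add atoms: methyltriphenylphosphonium bromide, C[P+](c1ccccc1)(c1ccccc1)c1ccccc1.[Br-]
Why: Wittig methylenation with the small, alkoxide-free ylide should convert the non-enolisable neopentyl aldehyde into the vinyl group (C7=C8) without touching the bulky silyl enol ether or any stereocentre.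

Step 4
Reactants: 5 {[(4S,5R)-4-ethenyl-3,4,5-trimethylcyclohex-1-en-1-yl]oxy}tri(propan-2-yl)silane
Product: 6 (4S,5R)-4-ethenyl-3,4,5-trimethylcyclohex-2-en-1-one
Conditions: Pd(OAc)2 (1.1 equiv), MeCN, 40 °C
Reagents that add atoms: none
Why: In the Saegusa–Ito oxidation the silyl enol ether hands its α-carbon (C2 of the target) to divalent palladium and β-hydride elimination can only take the hydrogen on the methyl-bearing carbon, so the regiodefined enol ether should become the C1=C2 enone and both epimers of 5 converge.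

Step 5
Reactants: 6 (4S,5R)-4-ethenyl-3,4,5-trimethylcyclohex-2-en-1-one
Product: 7 (4S,5R)-4-ethenyl-3,4,5-trimethylcyclohex-2-en-1-ol (mixture of C1 epimers)
Conditions: NaBH4, CeCl3·7H2O, MeOH, 0 °C
Reagents that add atoms: none
Why: Luche reduction should give clean 1,2-reduction of the enone to the allylic alcohol; the new carbinol centre is removed in step 7, so its configuration is irrelevant.

Step 6
Reactants: 7 (4S,5R)-4-ethenyl-3,4,5-trimethylcyclohex-2-en-1-ol
Product: 8 (4S,5R)-4-ethenyl-3,4,5-trimethylcyclohex-2-en-1-yl acetate (mixture of C1 epimers)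
Conditions: Ac2O, pyridine, 4-(dimethylamino)pyridine (cat.), CH2Cl2, rt
Reagents that add atoms: acetic anhydride, CC(=O)OC(C)=O
Why: Nucleophile-catalysed acylation of the unhindered secondary allylic alcohol provides the leaving group for palladium.

Step 7
Reactants: 8 (4S,5R)-4-ethenyl-3,4,5-trimethylcyclohex-2-en-1-yl acetate
Product: 9 (5R,6S)-6-ethenyl-1,5,6-trimethylcyclohex-1-ene
Conditions: Pd(PPh3)4 (5 mol %), LiBHEt3 (1.5 equiv, added last), THF, 0 °C → rt; pentane work-up, cold concentration (volatile)
Reagents that add atoms: none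
Why: In this palladium-catalysed allylic hydrogenolysis (Tsuji–Trost ionisation, then hydride transfer from the borohydride) zerovalent palladium should ionise the acetate to a π-allyl complex spanning C1–C3, and hydride should enter at the unhindered secondary terminus C3 and not at the fully substituted C1 beside the quaternary carbon, which leaves the C1=C2 olefin in place; formate is avoided because it delivers hydride to the more substituted terminus.

Step 8
Reactants: 10 geranyl acetate [(2E)-3,7-dimethylocta-2,6-dien-1-yl acetate]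
Product: 11 (2E)-5-(3,3-dimethyloxiran-2-yl)-3-methylpent-2-en-1-yl acetate (racemic at the epoxide)
Conditions: mCPBA (1.05 equiv), NaHCO3, CH2Cl2, −20 → 0 °C
Reagents that add atoms: 3-chloroperoxybenzoic acid, O=C(OO)c1cccc(Cl)c1
Why: Prilezhaev epoxidation should be selective for the distal, more electron-rich trisubstituted olefin, because the 2,3-olefin is deactivated by the allylic acetate.

Step 9
Reactants: 11 (2E)-5-(3,3-dimethyloxiran-2-yl)-3-methylpent-2-en-1-yl acetate
Product: 12 (2E)-3-methyl-6-oxohex-2-en-1-yl acetate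
Conditions: H5IO6, THF/H2O, 0 °C
Reagents that add atoms: none
Why: Periodic acid opens the epoxide to the diol and cleaves it in the same pot (glycol cleavage), which should give the aldehyde and acetone without touching the allylic acetate or the E olefin.

Step 10
Reactants: 12 (2E)-3-methyl-6-oxohex-2-en-1-yl acetate
Product: 14 (2E)-3-methylhept-2-en-6-yn-1-ol, via alkynyl acetate 13 (not isolated)
Conditions: dimethyl (1-diazo-2-oxopropyl)phosphonate, K2CO3, MeOH, 0 °C → rt
Reagents that add atoms: dimethyl (1-diazo-2-oxopropyl)phosphonate, CC(=O)C(=[N+]=[N-])P(=O)(OC)OC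
Why: Ohira–Bestmann (Seyferth–Gilbert) homologation converts the enolisable aldehyde into the terminal alkyne under the K2CO3/methanol conditions that also transesterify the acetate, so the free allylic alcohol should result in one operation.

Step 11
Reactants: 14 (2E)-3-methylhept-2-en-6-yn-1-ol
Product: 16 (2E)-3-methyloct-2-en-6-yn-1-ol, via dilithio alkoxide-acetylide 15 (not isolated)
Conditions: n-BuLi (2.2 equiv), THF, −78 → 0 °C; MeI (1.1 equiv), −78 °C → rt
Reagents that add atoms: iodomethane, CI
Why: The alkoxide–acetylide dianion should be alkylated by iodomethane at its far more nucleophilic carbon terminus (acetylide alkylation), giving the 2-alkyne.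

Step 12
Reactants: 16 (2E)-3-methyloct-2-en-6-yn-1-ol
Product: 18 (2E,6E)-7-iodo-3-methylocta-2,6-dien-1-ol, via alkenylzirconocene 17 (not isolated)
Conditions: Cp2Zr(H)Cl (2.5 equiv), THF, rt → 50 °C; then I2, 0 °C
Reagents that add atoms: iodine, II
Why: Hydrozirconation adds Zr–H syn across the alkyne and, with excess reagent under equilibrating conditions, places zirconium on the less hindered methyl-bearing carbon; iodinolysis with retention should give the (E)-2-iodo-2-alkene that fixes the C9=C10 geometry.

Step 13
Reactants: 9 (5R,6S)-6-ethenyl-1,5,6-trimethylcyclohex-1-ene; 18 (2E,6E)-7-iodo-3-methylocta-2,6-dien-1-ol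
Product: 20 (2E,6E)-3,7-dimethyl-9-[(1S,6R)-1,2,6-trimethylcyclohex-2-en-1-yl]nona-2,6-dien-1-ol, via B-alkyl-9-BBN borane 19 (not isolated)
Conditions: 9-BBN, THF, rt → 60 °C; then 18, PdCl2(dppf) (5 mol %; dppf = 1,1'-bis(diphenylphosphino)ferrocene), AsPh3, Cs2CO3, DMF/H2O, rt
Reagents that add atoms: none
Why: 9-BBN should hydroborate only the terminal vinyl group (boron on C8) and leave the hindered trisubstituted ring olefin, and the B-alkyl Suzuki–Miyaura coupling then joins C8 to C9 with retention of the vinyl iodide geometry.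

Step 14
Reactants: 20 (2E,6E)-3,7-dimethyl-9-[(1S,6R)-1,2,6-trimethylcyclohex-2-en-1-yl]nona-2,6-dien-1-ol
Product: 22 (5R,6S)-6-[(3E,7E)-9-bromo-3,7-dimethylnona-3,7-dien-1-yl]-1,5,6-trimethylcyclohex-1-ene, via allylic mesylate 21 (not isolated)
Conditions: MsCl, Et3N, THF, −40 °C; then LiBr, 0 °C; used crude
Reagents that add atoms: lithium bromide, [Li+].[Br-]
Why: Mesylation and bromide displacement in the same pot (SN2) should convert the primary allylic alcohol into the bromide under non-acidic conditions that preserve the olefin geometry.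

Step 15
Reactants: 23 hypotaurine (2-aminoethanesulfinic acid)
Product: 24 sodium 2-[(tert-butoxycarbonyl)amino]ethanesulfinate
Conditions: NaOH (1 equiv), Boc2O, H2O/1,4-dioxane, 0 °C → rt; freeze-drying
Reagents that add atoms: di-tert-butyl dicarbonate, CC(C)(C)OC(=O)OC(=O)OC(C)(C)C; sodium hydroxide, [Na+].[OH-]
Why: After deprotonation of the zwitterion the amine is acylated by Boc2O (Schotten–Baumann-type carbamate formation) while the sulfinate stays as its sodium salt.

Step 16
Reactants: 22 (5R,6S)-6-[(3E,7E)-9-bromo-3,7-dimethylnona-3,7-dien-1-yl]-1,5,6-trimethylcyclohex-1-ene; 24 sodium 2-[(tert-butoxycarbonyl)amino]ethanesulfinate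
Product: 25 tert-butyl N-[2-({(2E,6E)-3,7-dimethyl-9-[(1S,6R)-1,2,6-trimethylcyclohex-2-en-1-yl]nona-2,6-dien-1-yl}sulfonyl)ethyl]carbamate
Conditions: DMF, rt
Reagents that add atoms: none
Why: Sulfinate anions are alkylated at sulfur by soft allylic bromides (SN2 at the primary carbon), which should give the primary allylic sulfone directly at the sulfone oxidation level.

Step 17
Reactants: 25 tert-butyl N-[2-({(2E,6E)-3,7-dimethyl-9-[(1S,6R)-1,2,6-trimethylcyclohex-2-en-1-yl]nona-2,6-dien-1-yl}sulfonyl)ethyl]carbamate
Product: 27 2-({(2E,6E)-3,7-dimethyl-9-[(1S,6R)-1,2,6-trimethylcyclohex-2-en-1-yl]nona-2,6-dien-1-yl}sulfonyl)ethan-1-amine, via trimethylsilyl carbamate 26 (not isolated)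
Conditions: TMSOTf, 2,6-lutidine, CH2Cl2, 0 °C; then MeOH
Reagents that add atoms: none
Why: Silyl triflate-mediated carbamate cleavage (tert-butyl to trimethylsilyl carbamate, then methanolysis and decarboxylation) should remove the Boc group without protic acid, which spares the three trisubstituted olefins from cation chemistry.

Step 18
Reactants: 27 2-({(2E,6E)-3,7-dimethyl-9-[(1S,6R)-1,2,6-trimethylcyclohex-2-en-1-yl]nona-2,6-dien-1-yl}sulfonyl)ethan-1-amine
Product: 28 agelasidine C, 1-[2-({(2E,6E)-3,7-dimethyl-9-[(1S,6R)-1,2,6-trimethylcyclohex-2-en-1-yl]nona-2,6-dien-1-yl}sulfonyl)ethyl]guanidine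
Conditions: 1H-pyrazole-1-carboxamidine hydrochloride, i-Pr2NEt, DMF, rt; aq. NaOH work-up (free base)
Reagents that add atoms: 1H-pyrazole-1-carboxamidine hydrochloride, NC(=N)n1cccn1.Cl
Why: Amidine transfer from 1H-pyrazole-1-carboxamidine to the primary amine (guanylation) should give the unprotected guanidine directly, pyrazole being the leaving group.

**Compound list**

1 | (E)-pent-3-en-2-one | C/C=C/C(C)=O | starting material
2 | (E)-triisopropyl(penta-1,3-dien-2-yloxy)silane | C=C(O[Si](C(C)C)(C(C)C)C(C)C)/C=C/C | intermediate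
3 | (E)-2-methylbut-2-enal | C/C=C(\C)C=O | starting material
4 | (1S,6R)-1,2,6-trimethyl-4-[(triisopropylsilyl)oxy]cyclohex-3-ene-1-carbaldehyde, C2 epimers (1- and 6-methyl cis, formyl trans to the 6-methyl) | CC1C=C(O[Si](C(C)C)(C(C)C)C(C)C)C[C@@H](C)[C@]1(C)C=O | intermediate
5 | {[(4S,5R)-4-ethenyl-3,4,5-trimethylcyclohex-1-en-1-yl]oxy}tri(propan-2-yl)silane, C3 epimers | CC1C=C(O[Si](C(C)C)(C(C)C)C(C)C)C[C@@H](C)[C@]1(C)C=C | intermediate
6 | (4S,5R)-4-ethenyl-3,4,5-trimethylcyclohex-2-en-1-one | CC1=CC(=O)C[C@@H](C)[C@]1(C)C=C | intermediate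
7 | (4S,5R)-4-ethenyl-3,4,5-trimethylcyclohex-2-en-1-ol, C1 epimers | CC1=CC(O)C[C@@H](C)[C@]1(C)C=C | intermediate
8 | (4S,5R)-4-ethenyl-3,4,5-trimethylcyclohex-2-en-1-yl acetate, C1 epimers | CC1=CC(OC(C)=O)C[C@@H](C)[C@]1(C)C=C | intermediate
9 | (5R,6S)-6-ethenyl-1,5,6-trimethylcyclohex-1-ene | CC1=CCC[C@@H](C)[C@]1(C)C=C | intermediate
10 | geranyl acetate, (2E)-3,7-dimethylocta-2,6-dien-1-yl acetate | CC(C)=CCC/C(C)=C/COC(C)=O | starting material
11 | (2E)-5-(3,3-dimethyloxiran-2-yl)-3-methylpent-2-en-1-yl acetate, racemic at the epoxide | CC1(C)OC1CC/C(C)=C/COC(C)=O | intermediate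
12 | (2E)-3-methyl-6-oxohex-2-en-1-yl acetate | O=CCC/C(C)=C/COC(C)=O | intermediate
13 | (2E)-3-methylhept-2-en-6-yn-1-yl acetate | C#CCC/C(C)=C/COC(C)=O | intermediate (not isolated)
14 | (2E)-3-methylhept-2-en-6-yn-1-ol | C#CCC/C(C)=C/CO | intermediate
15 | dilithium salt of 14 (lithium alkoxide, lithium acetylide) | [Li]C#CCC/C(C)=C/CO[Li] | intermediate (not isolated)
16 | (2E)-3-methyloct-2-en-6-yn-1-ol | CC#CCC/C(C)=C/CO | intermediate
17 | (2E,6E)-alkenylzirconocene chloride at C7 with the O1 zirconocene chloride alkoxide | Cl[Zr](C1C=CC=C1)(C1C=CC=C1)/C(C)=C/CC/C(C)=C/CO[Zr](Cl)(C1C=CC=C1)C1C=CC=C1 | intermediate (not isolated)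
18 | (2E,6E)-7-iodo-3-methylocta-2,6-dien-1-ol | I/C(C)=C/CC/C(C)=C/CO | intermediate
19 | 9-{2-[(1S,6R)-1,2,6-trimethylcyclohex-2-en-1-yl]ethyl}-9-borabicyclo[3.3.1]nonane | CC1=CCC[C@@H](C)[C@]1(C)CCB1C2CCCC1CCC2 | intermediate (not isolated)
20 | (2E,6E)-3,7-dimethyl-9-[(1S,6R)-1,2,6-trimethylcyclohex-2-en-1-yl]nona-2,6-dien-1-ol | CC1=CCC[C@@H](C)[C@]1(C)CC/C(C)=C/CC/C(C)=C/CO | intermediate
21 | (2E,6E)-3,7-dimethyl-9-[(1S,6R)-1,2,6-trimethylcyclohex-2-en-1-yl]nona-2,6-dien-1-yl methanesulfonate | CC1=CCC[C@@H](C)[C@]1(C)CC/C(C)=C/CC/C(C)=C/COS(C)(=O)=O | intermediate (not isolated)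
22 | (5R,6S)-6-[(3E,7E)-9-bromo-3,7-dimethylnona-3,7-dien-1-yl]-1,5,6-trimethylcyclohex-1-ene | CC1=CCC[C@@H](C)[C@]1(C)CC/C(C)=C/CC/C(C)=C/CBr | intermediate
23 | hypotaurine, 2-aminoethanesulfinic acid | NCCS(=O)O | starting material
24 | sodium 2-[(tert-butoxycarbonyl)amino]ethanesulfinate | CC(C)(C)OC(=O)NCCS(=O)[O-].[Na+] | intermediate
25 | tert-butyl N-[2-({(2E,6E)-3,7-dimethyl-9-[(1S,6R)-1,2,6-trimethylcyclohex-2-en-1-yl]nona-2,6-dien-1-yl}sulfonyl)ethyl]carbamate | CC1=CCC[C@@H](C)[C@]1(C)CC/C(C)=C/CC/C(C)=C/CS(=O)(=O)CCNC(=O)OC(C)(C)C | intermediate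
26 | trimethylsilyl N-[2-({(2E,6E)-3,7-dimethyl-9-[(1S,6R)-1,2,6-trimethylcyclohex-2-en-1-yl]nona-2,6-dien-1-yl}sulfonyl)ethyl]carbamate | CC1=CCC[C@@H](C)[C@]1(C)CC/C(C)=C/CC/C(C)=C/CS(=O)(=O)CCNC(=O)O[Si](C)(C)C | intermediate (not isolated)
27 | 2-({(2E,6E)-3,7-dimethyl-9-[(1S,6R)-1,2,6-trimethylcyclohex-2-en-1-yl]nona-2,6-dien-1-yl}sulfonyl)ethan-1-amine | CC1=CCC[C@@H](C)[C@]1(C)CC/C(C)=C/CC/C(C)=C/CS(=O)(=O)CCN | intermediate
28 | agelasidine C | CC1=CCC[C@@H](C)[C@]1(C)CC/C(C)=C/CC/C(C)=C/CS(=O)(=O)CCN=C(N)N | target

**Count and risks**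

Total: 18 steps. Longest linear sequence: 12 steps (steps 1–7, 13, 14, 16, 17, 18).

Step 2. The β-methyl group of 3 may slow the cycloaddition so far that silyl transfer, 1,2-addition of the diene to the activated formyl group or diene decomposition take over, or a loosened transition state may erode facial selectivity. The fallback replaces asymmetric catalysis by resolution and sets out from 2 and 3. Me2AlCl (1 equiv, CH2Cl2, −78 °C) promotes the same cycloaddition without a chiral ligand and should give the racemic aldehyde F1. Methylenation as in step 3 gives the racemic vinyl silyl enol ether F2, and Pd(OAc)2 as in step 4 gives the racemic enone F3. Addition of lithiated (S)-N,S-dimethyl-S-phenylsulfoximine (THF, −78 °C) gives diastereomeric β-hydroxy sulfoximines. Those derived from the (4S,5R) enone, the hydroxy sulfoximine F4, are separated by chromatography and thermolysed (toluene, 110 °C), which releases the sulfoximine and returns to the route at enone 6.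

Step 7. Hydride may attack the acetate carbonyl faster than zerovalent palladium ionises the ester (returning alcohol 7), the π-allyl complex may lose a β-hydrogen to give a ring diene, or part of the hydride may be delivered to C1. The fallback uses direct displacement without palladium and sets out from alcohol 7. Corey–Kim chlorination (N-chlorosuccinimide, Me2S, CH2Cl2, −20 °C) should give the allylic chloride F5. LiBHEt3 (THF, 0 °C) then displaces chloride by hydride at the unhindered C3; either allylic isomer of the chloride leads to the same olefin. The sequence returns to the route at diene 9.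

Step 4. Transfer of the enolate from the bulky triisopropylsilyl group to palladium may be slow next to the quaternary carbon, so that palladium black deposits or protodesilylation to the saturated ketone competes. The fallback uses selenium in place of palladium and sets out from 5. PhSeCl (CH2Cl2, −78 °C) selenenylates the enol ether at its α-carbon to give the α-phenylselanyl ketone F6. H2O2/pyridine (CH2Cl2, 0 °C) oxidises it to the selenoxide F7, whose syn elimination can only use the hydrogen on the methyl-bearing carbon. The sequence returns to the route at enone 6.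

**Further compounds**

F1 | step 2 | racemic (1S*,6R*)-1,2,6-trimethyl-4-[(triisopropylsilyl)oxy]cyclohex-3-ene-1-carbaldehyde, C2 epimers, one enantiomer drawn | CC1C=C(O[Si](C(C)C)(C(C)C)C(C)C)C[C@@H](C)[C@]1(C)C=O
F2 | step 2 | racemic {[(4S*,5R*)-4-ethenyl-3,4,5-trimethylcyclohex-1-en-1-yl]oxy}tri(propan-2-yl)silane, C3 epimers, one enantiomer drawn | CC1C=C(O[Si](C(C)C)(C(C)C)C(C)C)C[C@@H](C)[C@]1(C)C=C
F3 | step 2 | racemic (4S*,5R*)-4-ethenyl-3,4,5-trimethylcyclohex-2-en-1-one, one enantiomer drawn | CC1=CC(=O)C[C@@H](C)[C@]1(C)C=C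
F4 | step 2 | (4S,5R)-4-ethenyl-3,4,5-trimethyl-1-{[(S)-N-methyl-S-phenylsulfonimidoyl]methyl}cyclohex-2-en-1-ol, C1 epimers | CC1=CC(O)(C[S@@](=O)(=NC)c2ccccc2)C[C@@H](C)[C@]1(C)C=C
F5 | step 7 | (5R,6S)-3-chloro-6-ethenyl-1,5,6-trimethylcyclohex-1-ene, C3 epimers | CC1=CC(Cl)C[C@@H](C)[C@]1(C)C=C
F6 | step 4 | (4S,5R)-4-ethenyl-3,4,5-trimethyl-2-(phenylselanyl)cyclohexan-1-one, C2/C3 epimers | CC1C([Se]c2ccccc2)C(=O)C[C@@H](C)[C@]1(C)C=C
F7 | step 4 | (4S,5R)-4-ethenyl-3,4,5-trimethyl-2-(phenylseleninyl)cyclohexan-1-one, C2/C3 epimers | CC1C([Se](=O)c2ccccc2)C(=O)C[C@@H](C)[C@]1(C)C=C
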